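**Strategy.** The route rests on disconnecting the γ-butyrolactone ring into a ketone C=O, ethylene and CO. The ring oxygen sits on the quaternary carbon C5, whose exocyclic neighbour is the carbinol carbon C1′. This vicinal C5–O/C1′–O pattern is the retron of an α-dicarbonyl compound, the substrate class that undergoes ruthenium-catalysed carbonylative [2+2+1] cycloaddition. The key step therefore builds the whole lactone, with its quaternary stereocentre, in one operation (new bonds C2–C3, C4–C5 and O1–C2) from a pyruvate ester of (−)-8-phenylmenthol, ethylene and CO. The ester carbon later becomes C1′ by acylation of a chain organozinc and reagent-controlled reduction.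

Key step: step 2

Remark: lactone numbering is O1, C2(=O), C3, C4, C5; compounds 1, 2, 10, 21 and allenylboronic acid pinacol ester are taken as commercial.

**Step 1**
Reactants: 1 (−)-8-phenylmenthol [(1R,2S,5R)-5-methyl-2-(2-phenylpropan-2-yl)cyclohexan-1-ol]; 2 pyruvic acid
Product: 3 (1R,2S,5R)-5-methyl-2-(2-phenylpropan-2-yl)cyclohexyl 2-oxopropanoate
Conditions: TsOH·H2O (cat.), toluene, reflux, Dean–Stark
Reagents that add atoms: none
Why: Acid-catalysed Fischer esterification with azeotropic removal of water should give the α-keto ester without touching the stereocentres of the auxiliary.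

**Step 2**
Reactants: 3 (−)-8-phenylmenthyl pyruvate; 4 ethylene; 5 carbon monoxide
Product: 6 (1R,2S,5R)-5-methyl-2-(2-phenylpropan-2-yl)cyclohexyl (2S)-2-methyl-5-oxotetrahydrofuran-2-carboxylate
Conditions: Ru3(CO)12 (2.5 mol %), P(4-CF3C6H4)3 (7.5 mol %), CO (5 atm), ethylene (3 atm), toluene, 160 °C; chromatography
Reagents that add atoms: none
Why: A zerovalent ruthenium carbonyl species from Ru3(CO)12 is bound by the ester carbonyl of 3 and takes the adjacent ketone C=O and ethylene into an oxaruthenacyclopentane (oxidative cyclisation, ketone carbon–CH2 bond), CO then inserts into the Ru–CH2 bond (CH2–C(=O) bond), and C–O reductive elimination releases the lactone and returns the catalyst. The closest known reaction type is the Ru3(CO)12-catalysed intermolecular carbonylative [2+2+1] cycloaddition (hetero-Pauson–Khand reaction) of α-keto esters and α-diketones with ethylene and CO. The γ-butyrolactone ring is closed by this [2+2+1] cycloaddition of C=O, C=C and CO, the last ring-forming event being acyl–oxygen reductive elimination at ruthenium. The new quaternary stereocentre is controlled by the 8-phenylmenthyl ester: in the chelated s-cis dicarbonyl the phenyl ring stacks over one face, so metal and ethylene should reach the exposed si face of the ketone and give the (S) centre, the sense that carbon nucleophiles show with this auxiliary. The step needs chemoselectivity for the ketone over the ester carbonyl, secured because only the ketone is activated by the neighbouring directing carbonyl, and facial selectivity, secured by the auxiliary; ethylene is symmetric, so no regiochemical question arises, and any minor diastereomer is removed by chromatography.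

**Step 3**
Reactants: 6 auxiliary ester of the lactone acid
Product: 9 (2S)-2-methyl-5-oxotetrahydrofuran-2-carboxylic acid, via dipotassium hydroxy-diacid salt 7 (not isolated), via free hydroxy-diacid 8 (not isolated)
Conditions: KOH, EtOH/H2O, 80 °C; Et2O extraction (recovers 1); aq. HCl to pH 1, EtOAc extraction; toluene, 80 °C
Reagents that add atoms: potassium hydroxide [K+].[OH-]; water O
Why: Saponification opens the lactone and cleaves the hindered ester by acyl–oxygen fission, the quaternary centre has no α-hydrogen and cannot epimerise, and the γ-hydroxy acid relactonises on acidification (5-exo-trig lactonisation).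

**Step 4**
Reactants: 10 tert-butyl(but-3-yn-1-yloxy)dimethylsilane
Product: 12 tert-butyl{[(3E)-4-iodo-3-methylbut-3-en-1-yl]oxy}dimethylsilane, via alkenyldimethylalane 11 (not isolated)
Conditions: Me3Al (2 equiv), Cp2ZrCl2 (0.25 equiv), CH2Cl2, 0 °C to rt; then I2, THF, −30 °C to 0 °C
Reagents that add atoms: trimethylaluminium C[Al](C)C; iodine II
Why: Zirconium-catalysed Negishi carboalumination adds methyl and aluminium syn across the terminal alkyne with methyl on the internal carbon, and iodinolysis of the C–Al bond with retention should give the (E)-iodide.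

**Step 5**
Reactants: 12 (E)-alkenyl iodide
Product: 15 (2E)-5-[(tert-butyldimethylsilyl)oxy]-3-methylpent-2-enal, via alkenyllithium 13 (not isolated), via lithium hemiaminal alkoxide 14 (not isolated)
Conditions: t-BuLi (2.1 equiv), Et2O, −78 °C; DMF, −78 °C to 0 °C; H2O
Reagents that add atoms: N,N-dimethylformamide CN(C)C=O
Why: Iodine–lithium exchange with retention of alkene geometry followed by formylation of the alkenyllithium with DMF (Bouveault-type formylation) should give the (E)-enal.

**Step 6**
Reactants: 15 (E)-enal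
Product: 17 (4S,5E)-8-[(tert-butyldimethylsilyl)oxy]-6-methyloct-5-en-1-yn-4-ol, via homopropargyl pinacol borate 16 (not isolated)
Conditions: (S)-3,3′-bis(2,4,6-triisopropylphenyl)-1,1′-binaphthyl-2,2′-diyl hydrogen phosphate ((S)-TRIP, 10 mol %), 4 Å MS, toluene, −20 °C to rt; aq. NaHCO3
Reagents that add atoms: allenylboronic acid pinacol ester C=C=CB1OC(C)(C)C(C)(C)O1
Why: Chiral phosphoric acid-catalysed allenylboration (asymmetric propargylation) runs through a closed six-membered transition state with γ-attack of the allenylboronate, and the (S)-catalyst is chosen because the (R)-catalyst is taken, by analogy with its allylborations, to deliver (R)-carbinols from aryl and alkenyl aldehydes, so attack on the si face should set the (S)-carbinol.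

**Step 7**
Reactants: 17 (S)-homopropargylic alcohol
Product: 18 (4S,5E)-8-[(tert-butyldimethylsilyl)oxy]-4-[(tert-butyldiphenylsilyl)oxy]-6-methyloct-5-en-1-yne
Conditions: TBDPSCl, imidazole, DMF, rt
Reagents that add atoms: tert-butyl(chloro)diphenylsilane CC(C)(C)[Si](Cl)(c1ccccc1)c1ccccc1
Why: Imidazole-promoted silylation gives a bulky secondary silyl ether that should survive the later acidic removal of the primary TBS group, and no stereocentre is touched.

**Step 8**
Reactants: 18 bis-silylated enyne
Product: 20 (1E,4S,5E)-8-[(tert-butyldimethylsilyl)oxy]-4-[(tert-butyldiphenylsilyl)oxy]-1-iodo-2,6-dimethylocta-1,5-diene, via dienyldimethylalane 19 (not isolated)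
Conditions: Me3Al (3 equiv), Cp2ZrCl2 (0.3 equiv), H2O (1 equiv), CH2Cl2, −20 °C; then I2, THF, −30 °C to 0 °C
Reagents that add atoms: trimethylaluminium C[Al](C)C; iodine II
Why: A second, water-accelerated Negishi carboalumination–iodinolysis installs the (E)-2-methylalkenyl iodide by syn carbometalation of the terminal alkyne, while the silyl ethers and the trisubstituted alkene are inert.

**Step 9**
Reactants: 21 2-(furan-3-yl)ethanol
Product: 22 3-(2-iodoethyl)furan
Conditions: I2, PPh3, imidazole, CH2Cl2, 0 °C
Reagents that add atoms: iodine II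
Why: Appel-type iodination converts the primary alcohol into the iodide by SN2 displacement of the alkoxyphosphonium ion, iodine being consumed by the phosphine before it can attack the furan.

**Step 10**
Reactants: 22 3-(2-iodoethyl)furan; 20 (E)-alkenyl iodide
Product: 24 tert-butyl{[(3E,5S,7E)-5-[(tert-butyldiphenylsilyl)oxy]-10-(furan-3-yl)-3,7-dimethyldeca-3,7-dien-1-yl]oxy}dimethylsilane, via furylethylzinc iodide 23 (not isolated)
Conditions: 22, Zn dust (activated with TMSCl and 1,2-dibromoethane), THF, 35 °C; then 20, PdCl2(dppf) (5 mol %), THF, rt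
Reagents that add atoms: none
Why: Direct zinc insertion gives the alkylzinc iodide, and Negishi sp2–sp3 cross-coupling with a bidentate-phosphine palladium catalyst, which suppresses β-hydride elimination, should join it to the alkenyl iodide with retention of the (E) geometry.

**Step 11**
Reactants: 24 bis-silyl ether
Product: 25 (3E,5S,7E)-5-[(tert-butyldiphenylsilyl)oxy]-10-(furan-3-yl)-3,7-dimethyldeca-3,7-dien-1-ol
Conditions: PPTS (0.2 equiv), MeOH, rt
Reagents that add atoms: none
Why: Mild acid-catalysed methanolysis (selective desilylation) should remove the unhindered primary TBS ether much faster than the bulky secondary TBDPS ether and leave the furan intact.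

**Step 12**
Reactants: 25 primary alcohol
Product: 26 3-[(3E,6S,7E)-6-[(tert-butyldiphenylsilyl)oxy]-10-iodo-4,8-dimethyldeca-3,7-dien-1-yl]furan
Conditions: I2, PPh3, imidazole, CH2Cl2, 0 °C
Reagents that add atoms: iodine II
Why: Appel-type iodination of the primary alcohol proceeds by SN2 displacement and leaves the allylic silyl ether and its stereocentre untouched.

**Step 13**
Reactants: 26 primary iodide; 9 (S)-lactone acid
Product: 29 (5S)-5-[(4E,6S,8E)-6-[(tert-butyldiphenylsilyl)oxy]-11-(furan-3-yl)-4,8-dimethylundeca-4,8-dienoyl]-5-methyldihydrofuran-2(3H)-one, via alkylzinc iodide 27 (not isolated), via acid chloride 28 (not isolated)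
Conditions: 9, (COCl)2, DMF (cat.), CH2Cl2, 0 °C to rt, evaporate; 26, Zn dust, LiCl, THF, 35 °C; combine, Pd(PPh3)4 (5 mol %), THF, 0 °C to rt
Reagents that add atoms: none
Why: The acid is activated as its chloride, the iodide is turned into the alkylzinc iodide by zinc insertion, and palladium-catalysed Negishi acylation should give the ketone without attack on the lactone because organozinc reagents do not add to esters, while the quaternary centre has no α-hydrogen and cannot epimerise.

**Step 14**
Reactants: 29 ketone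
Product: 31 (5S)-5-[(1R,4E,6S,8E)-6-[(tert-butyldiphenylsilyl)oxy]-11-(furan-3-yl)-1-hydroxy-4,8-dimethylundeca-4,8-dien-1-yl]-5-methyldihydrofuran-2(3H)-one, via catechol borate ester 30 (not isolated)
Conditions: (S)-2-methyl-CBS-oxazaborolidine (0.5 equiv), catecholborane (2 equiv), toluene, −78 °C to −40 °C; MeOH, then pH 7 buffer
Reagents that add atoms: none
Why: In this Corey–Bakshi–Shibata reduction the ketone should bind the oxazaborolidine anti to the quaternary lactone carbon (large group) and syn to the CH2 chain (small group), so hydride is delivered under reagent control to give the (R)-carbinol, the sense in which the (S)-catalyst reduces tert-alkyl and aryl methyl ketones, while catecholborane leaves lactone, alkenes and furan untouched.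

**Step 15**
Reactants: 31 silyl-protected diol
Product: 32 (5S)-5-[(1R,4E,6S,8E)-11-(furan-3-yl)-1,6-dihydroxy-4,8-dimethylundeca-4,8-dien-1-yl]-5-methyldihydrofuran-2(3H)-one
Conditions: TBAF, AcOH (1:1), THF, rt
Reagents that add atoms: none
Why: Fluoride-induced desilylation, buffered with acetic acid to prevent lactone opening or translactonisation onto the neighbouring hydroxyl, should free the allylic alcohol without ionising it.

**Compound list**

1 | (−)-8-phenylmenthol, (1R,2S,5R)-5-methyl-2-(2-phenylpropan-2-yl)cyclohexan-1-ol | C[C@@H]1CC[C@H]([C@@H](C1)O)C(C)(C)c1ccccc1 | starting material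
2 | pyruvic acid | CC(=O)C(=O)O | starting material
3 | (1R,2S,5R)-5-methyl-2-(2-phenylpropan-2-yl)cyclohexyl 2-oxopropanoate | C[C@@H]1CC[C@H]([C@@H](C1)OC(=O)C(C)=O)C(C)(C)c1ccccc1 | intermediate
4 | ethylene | C=C | starting material
5 | carbon monoxide | [C-]#[O+] | starting material
6 | (1R,2S,5R)-5-methyl-2-(2-phenylpropan-2-yl)cyclohexyl (2S)-2-methyl-5-oxotetrahydrofuran-2-carboxylate | C[C@@H]1CC[C@H]([C@@H](C1)OC(=O)[C@]1(C)CCC(=O)O1)C(C)(C)c1ccccc1 | intermediate
7 | dipotassium (2S)-2-hydroxy-2-methylpentanedioate | [K+].[K+].[O-]C(=O)CC[C@](C)(O)C([O-])=O | intermediate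
8 | (2S)-2-hydroxy-2-methylpentanedioic acid | OC(=O)CC[C@](C)(O)C(O)=O | intermediate
9 | (2S)-2-methyl-5-oxotetrahydrofuran-2-carboxylic acid | OC(=O)[C@]1(C)CCC(=O)O1 | intermediate
10 | tert-butyl(but-3-yn-1-yloxy)dimethylsilane | C#CCCO[Si](C)(C)C(C)(C)C | starting material
11 | [(1E)-4-[(tert-butyldimethylsilyl)oxy]-2-methylbut-1-en-1-yl]dimethylalane | C/C(=C\[Al](C)C)CCO[Si](C)(C)C(C)(C)C | intermediate
12 | tert-butyl{[(3E)-4-iodo-3-methylbut-3-en-1-yl]oxy}dimethylsilane | C/C(=C\I)CCO[Si](C)(C)C(C)(C)C | intermediate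
13 | [(1E)-4-[(tert-butyldimethylsilyl)oxy]-2-methylbut-1-en-1-yl]lithium | C/C(=C\[Li])CCO[Si](C)(C)C(C)(C)C | intermediate
14 | lithium (2E)-5-[(tert-butyldimethylsilyl)oxy]-1-(dimethylamino)-3-methylpent-2-en-1-olate | C/C(=C\C([O-])N(C)C)CCO[Si](C)(C)C(C)(C)C.[Li+] | intermediate
15 | (2E)-5-[(tert-butyldimethylsilyl)oxy]-3-methylpent-2-enal | C/C(=C\C=O)CCO[Si](C)(C)C(C)(C)C | intermediate
16 | 2-{[(4S,5E)-8-[(tert-butyldimethylsilyl)oxy]-6-methyloct-5-en-1-yn-4-yl]oxy}-4,4,5,5-tetramethyl-1,3,2-dioxaborolane | C/C(=C\[C@@H](OB1OC(C)(C)C(C)(C)O1)CC#C)CCO[Si](C)(C)C(C)(C)C | intermediate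
17 | (4S,5E)-8-[(tert-butyldimethylsilyl)oxy]-6-methyloct-5-en-1-yn-4-ol | C/C(=C\[C@@H](O)CC#C)CCO[Si](C)(C)C(C)(C)C | intermediate
18 | (4S,5E)-8-[(tert-butyldimethylsilyl)oxy]-4-[(tert-butyldiphenylsilyl)oxy]-6-methyloct-5-en-1-yne | C/C(=C\[C@@H](O[Si](c1ccccc1)(c1ccccc1)C(C)(C)C)CC#C)CCO[Si](C)(C)C(C)(C)C | intermediate
19 | [(1E,4S,5E)-8-[(tert-butyldimethylsilyl)oxy]-4-[(tert-butyldiphenylsilyl)oxy]-2,6-dimethylocta-1,5-dien-1-yl]dimethylalane | C/C(=C\[C@@H](O[Si](c1ccccc1)(c1ccccc1)C(C)(C)C)C/C(C)=C/[Al](C)C)CCO[Si](C)(C)C(C)(C)C | intermediate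
20 | (1E,4S,5E)-8-[(tert-butyldimethylsilyl)oxy]-4-[(tert-butyldiphenylsilyl)oxy]-1-iodo-2,6-dimethylocta-1,5-diene | C/C(=C\[C@@H](O[Si](c1ccccc1)(c1ccccc1)C(C)(C)C)C/C(C)=C/I)CCO[Si](C)(C)C(C)(C)C | intermediate
21 | 2-(furan-3-yl)ethanol | OCCc1ccoc1 | starting material
22 | 3-(2-iodoethyl)furan | ICCc1ccoc1 | intermediate
23 | [2-(furan-3-yl)ethyl]zinc iodide | I[Zn]CCc1ccoc1 | intermediate
24 | tert-butyl{[(3E,5S,7E)-5-[(tert-butyldiphenylsilyl)oxy]-10-(furan-3-yl)-3,7-dimethyldeca-3,7-dien-1-yl]oxy}dimethylsilane | C/C(=C\[C@@H](O[Si](c1ccccc1)(c1ccccc1)C(C)(C)C)C/C(C)=C/CCc1ccoc1)CCO[Si](C)(C)C(C)(C)C | intermediate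
25 | (3E,5S,7E)-5-[(tert-butyldiphenylsilyl)oxy]-10-(furan-3-yl)-3,7-dimethyldeca-3,7-dien-1-ol | C/C(=C\[C@@H](O[Si](c1ccccc1)(c1ccccc1)C(C)(C)C)C/C(C)=C/CCc1ccoc1)CCO | intermediate
26 | 3-[(3E,6S,7E)-6-[(tert-butyldiphenylsilyl)oxy]-10-iodo-4,8-dimethyldeca-3,7-dien-1-yl]furan | C/C(=C\[C@@H](O[Si](c1ccccc1)(c1ccccc1)C(C)(C)C)C/C(C)=C/CCc1ccoc1)CCI | intermediate
27 | [(3E,5S,7E)-5-[(tert-butyldiphenylsilyl)oxy]-10-(furan-3-yl)-3,7-dimethyldeca-3,7-dien-1-yl]zinc iodide | C/C(=C\[C@@H](O[Si](c1ccccc1)(c1ccccc1)C(C)(C)C)C/C(C)=C/CCc1ccoc1)CC[Zn]I | intermediate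
28 | (2S)-2-methyl-5-oxotetrahydrofuran-2-carbonyl chloride | ClC(=O)[C@]1(C)CCC(=O)O1 | intermediate
29 | (5S)-5-[(4E,6S,8E)-6-[(tert-butyldiphenylsilyl)oxy]-11-(furan-3-yl)-4,8-dimethylundeca-4,8-dienoyl]-5-methyldihydrofuran-2(3H)-one | C/C(=C\[C@@H](O[Si](c1ccccc1)(c1ccccc1)C(C)(C)C)C/C(C)=C/CCc1ccoc1)CCC(=O)[C@]1(C)CCC(=O)O1 | intermediate
30 | catechol borate ester of 31 (1,3,2-benzodioxaborol-2-yl ether at C1′) | C/C(=C\[C@@H](O[Si](c1ccccc1)(c1ccccc1)C(C)(C)C)C/C(C)=C/CCc1ccoc1)CC[C@@H](OB1Oc2ccccc2O1)[C@]1(C)CCC(=O)O1 | intermediate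
31 | (5S)-5-[(1R,4E,6S,8E)-6-[(tert-butyldiphenylsilyl)oxy]-11-(furan-3-yl)-1-hydroxy-4,8-dimethylundeca-4,8-dien-1-yl]-5-methyldihydrofuran-2(3H)-one | C/C(=C\[C@@H](O[Si](c1ccccc1)(c1ccccc1)C(C)(C)C)C/C(C)=C/CCc1ccoc1)CC[C@@H](O)[C@]1(C)CCC(=O)O1 | intermediate
32 | (5S)-5-[(1R,4E,6S,8E)-11-(furan-3-yl)-1,6-dihydroxy-4,8-dimethylundeca-4,8-dien-1-yl]-5-methyldihydrofuran-2(3H)-one | C/C(=C\[C@@H](O)C/C(C)=C/CCc1ccoc1)CC[C@@H](O)[C@]1(C)CCC(=O)O1 | target

**Step count.** Total: 15 steps. Longest linear sequence: 11 steps (steps 4–8 and 10–15, from 10).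

**Steps most likely to fail**

Step 2. The facial discrimination by the auxiliary may erode at 160 °C, and the hindered, enolisable pyruvate ester may turn over slowly or condense with itself. Fallback, setting out from 4 and 5 and returning at 9: the same ruthenium-catalysed [2+2+1] cycloaddition is run on achiral methyl pyruvate F1 and should give racemic methyl 2-methyl-5-oxotetrahydrofuran-2-carboxylate F2. Hydrolysis with aqueous HCl gives racemic 2-methyl-5-oxotetrahydrofuran-2-carboxylic acid F3, which is resolved by fractional crystallisation of its cinchonidine salts. The salt of the (S)-acid, cinchonidinium (2S)-2-methyl-5-oxotetrahydrofuran-2-carboxylate F4, is taken from the crystals or the mother liquor, whichever holds it, and dilute HCl liberates 9. Stereocontrol thus passes from auxiliary induction to classical resolution.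

Step 6. The catalyst may discriminate the faces of this β,β-disubstituted enal poorly, or the boronate may react through the competing allenyl-forming pathway. Fallback, setting out from 15 and returning at 17: zinc-mediated Barbier propargylation (propargyl bromide, Zn, THF/aq. NH4Cl) should give racemic 8-[(tert-butyldimethylsilyl)oxy]-6-methyloct-5-en-1-yn-4-ol F5. Esterification with (S)-O-methylmandelic acid (DCC, DMAP) gives two diastereomeric esters that are separated by chromatography. The (S)-O-methylmandelate of the (S)-alcohol F6, assigned by the mandelate NMR model, is cleaved with K2CO3 in MeOH to give 17.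

Step 14. The inherent facial bias of the α-acyloxy ketone may oppose the catalyst, or reduction next to the quaternary centre may be slow enough for the uncatalysed background reaction to lower the selectivity. Fallback, setting out from 29 and returning at 31: Luche reduction (NaBH4, CeCl3·7H2O, MeOH, −78 °C) without reagent control should give 31 together with its C1′ epimer, the (1S)-alcohol F7. The two diastereomers differ at a carbinol next to the quaternary centre and are separated by chromatography. F7 is oxidised back to 29 with Dess–Martin periodinane and recycled.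

**Further compounds**

F1 | step 2 | methyl pyruvate | COC(=O)C(C)=O
F2 | step 2 | racemic methyl 2-methyl-5-oxotetrahydrofuran-2-carboxylate | COC(=O)C1(C)CCC(=O)O1
F3 | step 2 | racemic 2-methyl-5-oxotetrahydrofuran-2-carboxylic acid | OC(=O)C1(C)CCC(=O)O1
F4 | step 2 | cinchonidinium (2S)-2-methyl-5-oxotetrahydrofuran-2-carboxylate | [O-]C(=O)[C@]1(C)CCC(=O)O1.C=C[C@H]1C[NH+]2CC[C@H]1C[C@H]2[C@@H](c1ccnc2ccccc12)O
F5 | step 6 | racemic (5E)-8-[(tert-butyldimethylsilyl)oxy]-6-methyloct-5-en-1-yn-4-ol | C/C(=C\C(O)CC#C)CCO[Si](C)(C)C(C)(C)C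
F6 | step 6 | (4S,5E)-8-[(tert-butyldimethylsilyl)oxy]-6-methyloct-5-en-1-yn-4-yl (2S)-2-methoxy-2-phenylacetate | C/C(=C\[C@@H](OC(=O)[C@@H](OC)c1ccccc1)CC#C)CCO[Si](C)(C)C(C)(C)C
F7 | step 14 | (5S)-5-[(1S,4E,6S,8E)-6-[(tert-butyldiphenylsilyl)oxy]-11-(furan-3-yl)-1-hydroxy-4,8-dimethylundeca-4,8-dien-1-yl]-5-methyldihydrofuran-2(3H)-one | C/C(=C\[C@@H](O[Si](c1ccccc1)(c1ccccc1)C(C)(C)C)C/C(C)=C/CCc1ccoc1)CC[C@H](O)[C@]1(C)CCC(=O)O1
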